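## Retrosynthetic overview

1. Numbering used throughout: ring C1 (CH bearing the side chain), C2 (CH–O-angelate), C3–C4 (ring epoxide, CH3 on C4), C5 (C=O), C6 (CH–OAc); side chain C7(=C8H2)–C9H(O-angelate)–C10H2–C11H–C12Me2 (epoxide).
2. Target ⇐ angeloylation of the C2/C9 diol ⇐ C2–OH-directed nucleophilic epoxidation of the C3=C4–C5=O enone ⇐ enolate (E1cB) opening of the oxygen bridge C3–O–C6 of a 7-oxanorbornanone (C6–O kept and acetylated). The C7–C9 bond is made before that by Nozaki–Hiyama–Kishi coupling of a C7 vinyl iodide with the epoxy aldehyde C9–C12.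
3. 7-Oxanorbornene ⇐ Diels–Alder union of a 3-siloxy-4-alkynylfuran (C6=C1–C2=C3 plus the future bridge oxygen) with a chiral methylketene equivalent (C4=C5, an ethylidene dioxolanone), forming C5–C6 and C3–C4.
4. Enabling feature: C3 and C6, the two oxygen-bearing carbons that sit 1,4 across the carbocycle, flank C1–C2 with C2 also oxygenated, so C6–C1–C2–C3 plus one oxygen is a 3-oxyfuran. C5 (ketone) with its methyl-bearing neighbour C4 is a ketene-type dienophile, and the C3–C4 epoxide next to C5=O is the mark of the enone that the bridge opening sets free.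
5. Ring order: furan (bought) → carbocycle closed as the 7-oxanorbornene (key step) → oxygen bridge opened → ring epoxide last; the side-chain epoxide is made separately by Shi epoxidation.

Key step: step 6

Remark 1: β is the face of the carbocycle that carries the C6 oxygen (the side of the oxygen bridge, exo, in the bicyclic intermediates); α is the opposite face (endo). Bicyclic names use the locants of 7-oxabicyclo[2.2.1]heptane (bicycle C1 = target C6, C2 = C5, C3 = C4, C4 = C3, C5 = C2, C6 = C1).

Remark 2 (assumption on the chemistry): dienophile 12 is expected mainly as the Z isomer and to react with its lactone carbonyl exo. The configuration created at C4 and C5 is irrelevant, since both centres become sp2 later. If the endo mode dominated, the antipodal dienophile from (S)-2-hydroxybutanoic acid would give the same ring configuration.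

## Route

Step 1
Reactants: 1 3,4-dibromofuran; 2 ethynyltrimethylsilane
Product: 3 3-bromo-4-[(trimethylsilyl)ethynyl]furan
Conditions: Pd(PhCN)2Cl2 (3 mol%), P(t-Bu)3 (6 mol%), CuI (2 mol%), i-Pr2NH, dioxane, 25 °C; 1 in 2.5-fold excess (recovered)
Reagents that add atoms: none
Why: Sonogashira coupling with an electron-rich phosphine that activates the furyl bromide at room temperature; the excess of dibromide should keep the reaction at mono-alkynylation.

Step 2
Reactants: 3 3-bromo-4-[(trimethylsilyl)ethynyl]furan
Product: 6 4-[(trimethylsilyl)ethynyl]furan-3(2H)-one, via furyllithium 4 (not isolated), via lithium furylborate 5 (not isolated)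
Conditions: n-BuLi, Et2O, −78 °C; B(OMe)3, −78 → 0 °C; then 30% H2O2, aq. NaHCO3, 0 °C
Reagents that add atoms: hydrogen peroxide, OO
Why: bromine–lithium exchange at −78 °C (where a 3-furyllithium does not rearrange), borylation and oxidative C–B to C–O conversion should give the 3-hydroxyfuran, which rests as its keto tautomer, while the bicarbonate buffer spares the C-silyl alkyne.

Step 3
Reactants: 6 4-[(trimethylsilyl)ethynyl]furan-3(2H)-one
Product: 7 3-(tert-butyldimethylsilyloxy)-4-[(trimethylsilyl)ethynyl]furan
Conditions: TBSOTf, Et3N, CH2Cl2, 0 °C; used without chromatography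
Reagents that add atoms: tert-butyldimethylsilyl trifluoromethanesulfonate, CC(C)(C)[Si](C)(C)OS(=O)(=O)C(F)(F)F
Why: soft enolisation and O-silylation of the furanone restores the aromatic furan and gives the electron-rich 3-siloxyfuran diene.

Step 4
Reactants: 8 (R)-2-hydroxybutanoic acid; 9 pivalaldehyde
Product: 10 (2R,5R)-2-tert-butyl-5-ethyl-1,3-dioxolan-4-one (cis)
Conditions: TsOH·H2O (cat.), H2SO4 (cat.), pentane, reflux, water separator; crystallisation from pentane at −78 °C
Reagents that add atoms: none
Why: acid-catalysed acetalisation under equilibrating conditions should favour the cis acetal, whose new C2 centre (set relative to C5, purified by crystallisation) stores the chirality after C5 becomes sp2.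

Step 5
Reactants: 10 (2R,5R)-2-tert-butyl-5-ethyl-1,3-dioxolan-4-one
Product: 12 (2R,Z)-2-tert-butyl-5-ethylidene-1,3-dioxolan-4-one, via bromide 11 (not isolated)
Conditions: NBS, AIBN (cat.), PhCF3, 80 °C; then DBU, CH2Cl2, 0 °C
Reagents that add atoms: none
Why: radical bromination at the captodative C5–H followed by E2 loss of HBr toward the ethyl CH2 should give the alkylidene dioxolanone with the C2 acetal centre untouched.

Step 6
Reactants: 7 3-(tert-butyldimethylsilyloxy)-4-[(trimethylsilyl)ethynyl]furan; 12 (2R,Z)-2-tert-butyl-5-ethylidene-1,3-dioxolan-4-one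
Product: 13 (2'R)-2'-tert-butyl-5-(tert-butyldimethylsilyloxy)-3-endo-methyl-6-[(trimethylsilyl)ethynyl]spiro[7-oxabicyclo[2.2.1]hept-5-ene-2,5'-[1,3]dioxolan]-4'-one (lactone C=O exo)
Conditions: toluene (3 M), 2,6-di-tert-butyl-4-methylphenol (cat.), 60 °C, sealed tube (CH2Cl2, 1.2 GPa, 25 °C if conversion stalls); filtration through Et3N-deactivated silica
Reagents that add atoms: none
Why: A thermal, concerted but asynchronous normal-demand Diels–Alder reaction is expected: the C2 siloxy group makes C3 of furan 7 the most nucleophilic terminus, which bonds to the acrylate-type β-carbon C4 of 12, while C6 bonds to the captodative carbon C5, and the alkyne at C1 (unlike a vinyl group) offers no second diene. The closest known reaction types are the cycloadditions of 3-alkoxy- and 3-siloxyfurans with ketene equivalents and those of 2-tert-butyl-5-methylene-1,3-dioxolan-4-ones used as chiral ketene equivalents. The six-membered carbocycle C1–C6 is closed by a suprafacial [4π+2π] union that leaves the furan oxygen as a one-atom bridge between C3 and C6. C6 and C3 are set together by the furan face that meets the dienophile: 12 should react on its face anti to the tert-butyl group and, with the lactone carbonyl exo (toward the oxygen bridge), the (2R) acetal delivers the bridgehead configuration that becomes (6S), whereas the centres at C4 and C5 are transient. The step needs regioselectivity (secured by the siloxy group), π-facial selectivity (secured by the tert-butyl acetal) and exo selectivity (the known preference of this dienophile class); any endo adduct is a diastereomer and can be removed at 15.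

Step 7
Reactants: 13 Diels–Alder adduct
Product: 15 (2'R)-2'-tert-butyl-5-endo-hydroxy-3-endo-methyl-6-endo-[(trimethylsilyl)ethynyl]spiro[7-oxabicyclo[2.2.1]heptane-2,5'-[1,3]dioxolan]-4'-one, via ketone 14 (not isolated)
Conditions: HF·pyridine, pyridine, THF, 0 °C; cold aq. NaHCO3 work-up; then NaBH4, CeCl3·7H2O, MeOH, −78 °C
Reagents that add atoms: none
Why: buffered cleavage of the silyl enol ether should protonate C1 kinetically on the open exo face (alkyne endo, α) and Luche reduction should deliver hydride to C2 from the same exo face (hydroxyl endo, α), so C1 and C2 are set cis and anti to the bridge, while the non-basic medium avoids β-elimination of the bridge from the C2 ketone.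

Step 8
Reactants: 15 endo alcohol
Product: 17 6-endo-ethynyl-5-endo-hydroxy-3-endo-methyl-7-oxabicyclo[2.2.1]heptan-2-one, via hydroxy acid 16 (not isolated)
Conditions: LiOH, THF/MeOH/H2O, 0 → 25 °C; 1 M HCl to pH 3, extraction; then Pb(OAc)4, CH2Cl2, 0 °C
Reagents that add atoms: none
Why: saponification of the acylal-type lactone should free the tertiary α-hydroxy acid (and protodesilylate the alkyne), and lead tetraacetate cleaves α-hydroxy acids by oxidative decarboxylation to the ketone, here C5, under non-basic conditions that leave the bridge closed.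

Step 9
Reactants: 17 bicyclic alkynyl ketone
Product: 18 5-endo-hydroxy-3-endo-methyl-6-endo-[1-(triethylsilyl)ethenyl]-7-oxabicyclo[2.2.1]heptan-2-one
Conditions: [Cp*Ru(MeCN)3]PF6 (2 mol%), Et3SiH, CH2Cl2, 0 → 25 °C
Reagents that add atoms: triethylsilane, CC[SiH](CC)CC
Why: cationic ruthenium-catalysed hydrosilylation of terminal alkynes places silicon on the internal carbon (1,1-disubstituted vinylsilane) and tolerates ketones and free hydroxyl groups.

Step 10
Reactants: 18 vinylsilane
Product: 19 5-endo-hydroxy-6-endo-(1-iodoethenyl)-3-endo-methyl-7-oxabicyclo[2.2.1]heptan-2-one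
Conditions: NIS, 2,6-lutidine, (CF3)2CHOH, 0 °C
Reagents that add atoms: N-iodosuccinimide, O=C1CCC(=O)N1I
Why: ipso-iododesilylation of the vinylsilane through the β-silyl cation, which is fast in hexafluoroisopropanol, should give the 2-iodoalkene without touching ketone or alcohol.

Step 11
Reactants: 20 4-methylpent-3-en-1-ol
Product: 21 2-[(2S)-3,3-dimethyloxiran-2-yl]ethan-1-ol
Conditions: L-fructose-derived diacetonide ketone catalyst (enantiomer of the usual Shi epoxidation catalyst, 30 mol%), KHSO5 (as Oxone), K2CO3, n-Bu4NHSO4, MeCN/dimethoxymethane/aq. borate buffer (pH 10.5), 0 °C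
Reagents that add atoms: potassium peroxymonosulfate, [K+].[O-]S(=O)(=O)OO
Why: Shi epoxidation through the chiral dioxirane and a spiro transition state; the L-series catalyst should give the (S) epoxide of this trisubstituted alkene, and the basic buffer avoids cyclisation of the hydroxy epoxide.

Step 12
Reactants: 21 (S)-epoxy alcohol
Product: 22 2-[(2S)-3,3-dimethyloxiran-2-yl]acetaldehyde
Conditions: Dess–Martin periodinane, NaHCO3, CH2Cl2, 0 °C; used at once
Reagents that add atoms: none
Why: buffered Dess–Martin oxidation is close to neutral and should deliver the β,γ-epoxy aldehyde without epoxide opening or β-elimination.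

Step 13
Reactants: 19 vinyl iodide; 22 (S)-epoxy aldehyde
Product: 23 6-endo-{(3R)-4-[(2S)-3,3-dimethyloxiran-2-yl]-3-hydroxybut-1-en-2-yl}-5-endo-hydroxy-3-endo-methyl-7-oxabicyclo[2.2.1]heptan-2-one
Conditions: CrCl2 (4 equiv), NiCl2 (2 mol%), chiral 2-(2-methanesulfonamidoaryl)oxazoline ligand (4.4 equiv), Et3N, THF, 25 °C
Reagents that add atoms: none
Why: Nozaki–Hiyama–Kishi coupling, in which the alkenylchromium species adds to the aldehyde only (ketone, epoxide and free hydroxyl tolerated); the sulfonamide ligand on chromium controls the aldehyde face, its antipode being chosen for the (9R) carbinol, and any 9-epimer is a separable diastereomer.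

Step 14
Reactants: 23 diol
Product: 24 bis(triethylsilyl) ether of 23 (C2–OSiEt3 and C9–OSiEt3)
Conditions: Et3SiCl, imidazole, DMF, 0 → 25 °C
Reagents that add atoms: chlorotriethylsilane, CC[Si](Cl)(CC)CC
Why: silylation of both secondary alcohols under non-enolising conditions sets them apart from the C6 oxygen that the next step releases.

Step 15
Reactants: 24 bis(triethylsilyl) ether
Product: 26 6β-acetoxy-4-methyl-2α,9-bis(triethylsilyloxy) cyclohex-3-en-5-one carrying the C7–C12 side chain at C1α, via lithium alkoxide 25 (not isolated)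
Conditions: LiN(SiMe3)2 (1.1 equiv), THF, −78 → −20 °C; then Ac2O, −78 → 0 °C
Reagents that add atoms: acetic anhydride, CC(=O)OC(C)=O
Why: base-induced E1cB opening of 7-oxanorbornanones is known chemistry; C4 is the only enolisable position (C6 is a bridgehead), its enolate expels the C3–O bond with release of the bicyclic strain, and the C6 alkoxide, whose configuration is untouched, is acetylated in the flask.

Step 16
Reactants: 26 acetoxy enone
Product: 27 6β-acetoxy-2α,9-dihydroxy enone (diol)
Conditions: TBAF, AcOH (1:1), THF, 0 °C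
Reagents that add atoms: none
Why: acetic acid-buffered fluoride should cleave both triethylsilyl ethers at near-neutral pH, which protects the α-acetoxy enone from base and the hydroxy epoxide from acid-induced cyclisation.

Step 17
Reactants: 27 enone diol
Product: 28 6β-acetoxy-3α,4α-epoxy-2α,9-dihydroxy ketone (epoxy ketone diol)
Conditions: t-BuOOH (anhydrous, in decane), DBU, CH2Cl2, 0 °C
Reagents that add atoms: tert-butyl hydroperoxide, CC(C)(C)OO
Why: nucleophilic (Weitz–Scheffer) epoxidation of the enone, in which the pseudoaxial C2–OH should hydrogen-bond the peroxide anion and deliver it to C3 on its own α face (hydroxyl-directed, syn), so that enolate closure gives the cis-fused epoxide at C3/C4 on the face opposite the equatorial C6 acetate.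

Step 18
Reactants: 28 epoxy ketone diol; 29 angelic acid
Product: 31 target CNP0407453.2, via mixed anhydride 30 (not isolated)
Conditions: 29 (3 equiv), 2,4,6-trichlorobenzoyl chloride, Et3N, toluene, 25 °C; then 28, DMAP, toluene, 25 → 50 °C
Reagents that add atoms: none
Why: Yamaguchi esterification, in which the preformed mixed anhydride acylates both secondary alcohols (C2 and C9) through the acylpyridinium ion under conditions known to keep the Z geometry of angelates.

## Compound list

1 | 3,4-dibromofuran | Brc1cocc1Br | starting material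
2 | ethynyltrimethylsilane | C#C[Si](C)(C)C | starting material
3 | 3-bromo-4-[(trimethylsilyl)ethynyl]furan | Brc1cocc1C#C[Si](C)(C)C | intermediate
4 | {4-[(trimethylsilyl)ethynyl]furan-3-yl}lithium | [Li]c1cocc1C#C[Si](C)(C)C | intermediate (not isolated)
5 | lithium trimethoxy{4-[(trimethylsilyl)ethynyl]furan-3-yl}borate | [Li+].CO[B-](OC)(OC)c1cocc1C#C[Si](C)(C)C | intermediate (not isolated)
6 | 4-[(trimethylsilyl)ethynyl]furan-3(2H)-one | O=C1COC=C1C#C[Si](C)(C)C | intermediate
7 | 3-(tert-butyldimethylsilyloxy)-4-[(trimethylsilyl)ethynyl]furan | CC(C)(C)[Si](C)(C)Oc1cocc1C#C[Si](C)(C)C | intermediate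
8 | (R)-2-hydroxybutanoic acid | CC[C@@H](O)C(=O)O | starting material
9 | pivalaldehyde (2,2-dimethylpropanal) | CC(C)(C)C=O | starting material
10 | (2R,5R)-2-tert-butyl-5-ethyl-1,3-dioxolan-4-one (cis) | CC[C@H]1O[C@@H](C(C)(C)C)OC1=O | intermediate
11 | (2S)-5-bromo-2-tert-butyl-5-ethyl-1,3-dioxolan-4-one (Br trans to tert-butyl) | CC[C@@]1(Br)O[C@@H](C(C)(C)C)OC1=O | intermediate (not isolated)
12 | (2R,Z)-2-tert-butyl-5-ethylidene-1,3-dioxolan-4-one | C/C=C1\O[C@@H](C(C)(C)C)OC1=O | intermediate
13 | Diels–Alder adduct: (2'R)-2'-tert-butyl-5-(tert-butyldimethylsilyloxy)-3-endo-methyl-6-[(trimethylsilyl)ethynyl]spiro[7-oxabicyclo[2.2.1]hept-5-ene-2,5'-[1,3]dioxolan]-4'-one, lactone C=O exo | O=C1O[C@H](C(C)(C)C)O[C@]12[C@@H](C)[C@@H]3O[C@H]2C(C#C[Si](C)(C)C)=C3O[Si](C)(C)C(C)(C)C | intermediate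
14 | (2'R)-2'-tert-butyl-3-endo-methyl-6-endo-[(trimethylsilyl)ethynyl]spiro[7-oxabicyclo[2.2.1]heptane-2,5'-[1,3]dioxolane]-4',5-dione | O=C1O[C@H](C(C)(C)C)O[C@]12[C@@H](C)[C@@H]3O[C@H]2[C@H](C#C[Si](C)(C)C)C3=O | intermediate (not isolated)
15 | (2'R)-2'-tert-butyl-5-endo-hydroxy-3-endo-methyl-6-endo-[(trimethylsilyl)ethynyl]spiro[7-oxabicyclo[2.2.1]heptane-2,5'-[1,3]dioxolan]-4'-one | O=C1O[C@H](C(C)(C)C)O[C@]12[C@@H](C)[C@@H]3O[C@H]2[C@H](C#C[Si](C)(C)C)[C@@H]3O | intermediate
16 | 6-endo-ethynyl-2-endo,5-endo-dihydroxy-3-endo-methyl-7-oxabicyclo[2.2.1]heptane-2-exo-carboxylic acid | O=C(O)[C@]1(O)[C@@H](C)[C@@H]2O[C@H]1[C@H](C#C)[C@@H]2O | intermediate (not isolated)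
17 | 6-endo-ethynyl-5-endo-hydroxy-3-endo-methyl-7-oxabicyclo[2.2.1]heptan-2-one | O=C1[C@@H](C)[C@@H]2O[C@H]1[C@H](C#C)[C@@H]2O | intermediate
18 | 5-endo-hydroxy-3-endo-methyl-6-endo-[1-(triethylsilyl)ethenyl]-7-oxabicyclo[2.2.1]heptan-2-one | O=C1[C@@H](C)[C@@H]2O[C@H]1[C@H](C(=C)[Si](CC)(CC)CC)[C@@H]2O | intermediate
19 | 5-endo-hydroxy-6-endo-(1-iodoethenyl)-3-endo-methyl-7-oxabicyclo[2.2.1]heptan-2-one | O=C1[C@@H](C)[C@@H]2O[C@H]1[C@H](C(I)=C)[C@@H]2O | intermediate
20 | 4-methylpent-3-en-1-ol | CC(C)=CCCO | starting material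
21 | 2-[(2S)-3,3-dimethyloxiran-2-yl]ethan-1-ol | OCC[C@@H]1OC1(C)C | intermediate
22 | 2-[(2S)-3,3-dimethyloxiran-2-yl]acetaldehyde | O=CC[C@@H]1OC1(C)C | intermediate
23 | 6-endo-{(3R)-4-[(2S)-3,3-dimethyloxiran-2-yl]-3-hydroxybut-1-en-2-yl}-5-endo-hydroxy-3-endo-methyl-7-oxabicyclo[2.2.1]heptan-2-one | O=C1[C@@H](C)[C@@H]2O[C@H]1[C@H](C(=C)[C@@H](C[C@@H]1OC1(C)C)O)[C@@H]2O | intermediate
24 | bis(triethylsilyl) ether of 23 (C2–O and C9–O) | O=C1[C@@H](C)[C@@H]2O[C@H]1[C@H](C(=C)[C@@H](C[C@@H]1OC1(C)C)O[Si](CC)(CC)CC)[C@@H]2O[Si](CC)(CC)CC | intermediate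
25 | lithium C6 alkoxide of the ring-opened enone (C3=C4–C5=O, C2 and C9 as triethylsilyl ethers) | [Li+].[O-][C@@H]1C(=O)C(C)=C[C@@H](O[Si](CC)(CC)CC)[C@H]1C(=C)[C@@H](C[C@@H]2OC2(C)C)O[Si](CC)(CC)CC | intermediate (not isolated)
26 | 6β-acetoxy-4-methyl-2α,9-bis(triethylsilyloxy) cyclohex-3-en-5-one with the C7–C12 side chain at C1α | CC(=O)O[C@@H]1C(=O)C(C)=C[C@@H](O[Si](CC)(CC)CC)[C@H]1C(=C)[C@@H](C[C@@H]2OC2(C)C)O[Si](CC)(CC)CC | intermediate
27 | 6β-acetoxy-2α,9-dihydroxy enone (diol of 26) | CC(=O)O[C@@H]1C(=O)C(C)=C[C@@H](O)[C@H]1C(=C)[C@@H](C[C@@H]2OC2(C)C)O | intermediate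
28 | 6β-acetoxy-3α,4α-epoxy-2α,9-dihydroxy ketone (ring epoxide cis to C2–OH) | C=C([C@@H]1[C@H](O)[C@@H]2O[C@]2(C)C(=O)[C@H]1OC(C)=O)[C@@H](C[C@@H]1OC1(C)C)O | intermediate
29 | angelic acid, (Z)-2-methylbut-2-enoic acid | C/C=C(/C)C(=O)O | starting material
30 | (Z)-2-methylbut-2-enoic 2,4,6-trichlorobenzoic anhydride | C/C=C(/C)C(=O)OC(=O)c1c(Cl)cc(Cl)cc1Cl | intermediate (not isolated)
31 | CNP0407453.2, (1R,2S,3S,4S,6S,9R,11S) in the numbering of the overview | C=C([C@@H]1[C@H](OC(=O)/C(C)=C\C)[C@@H]2O[C@]2(C)C(=O)[C@H]1OC(C)=O)[C@@H](C[C@@H]1OC1(C)C)OC(=O)/C(C)=C\C | target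

## Step count and risks

Total step count: 18. Longest linear sequence: 14 steps (steps 1–3, 6–10 and 13–18, from 3,4-dibromofuran).

Three steps most likely to fail:

1. Step 6 (key cycloaddition). What may go wrong: slow cycloaddition of the trisubstituted captodative alkene, cycloreversion of the adduct on heating, and leakage through the endo mode.

2. Step 17 (directed epoxidation). What may go wrong: loss of the C6 acetate by acyl transfer to the peroxide anion, and insufficient hydroxyl direction so that attack anti to the C2 oxygen competes. Fallback, which sets out from 24 and comes back at 31: step 15 is run with t-BuMe2SiCl in place of Ac2O (via 25) to give the C6 tert-butyldimethylsilyl ether F3. Both triethylsilyl ethers are removed selectively (HF·pyridine with excess pyridine, THF, 0 °C) to the diol F4. Epoxidation (t-BuOOH, DBU), now with no ester present and with the bulky β-silyloxy group reinforcing α attack, gives the epoxy ketone diol F5. Yamaguchi angeloylation with 30 gives the bis-angelate F6, HF·pyridine frees the C6 alcohol F7, and Ac2O/pyridine/DMAP gives 31.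

3. Step 13 (fragment coupling). What may go wrong: decomposition of the β,γ-epoxy aldehyde under the Lewis-acidic chromium conditions (β-elimination, cyclisation of the chromium alkoxide onto the epoxide) and incomplete reagent control at C9. Fallback, which sets out from 20 and 19 and comes back at 23: 20 is oxidised (Dess–Martin periodinane, NaHCO3) to 4-methylpent-3-enal F1, which is coupled with 19 under the conditions of step 13 to the diene diol F2. Shi epoxidation with the L-fructose-derived catalyst, which should act only on the electron-rich trisubstituted alkene, then gives 23. A 9-epimer remains a separable diastereomer in either sequence.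

## Further compounds

F1 | step 13 | 4-methylpent-3-enal | CC(C)=CCC=O
F2 | step 13 | 5-endo-hydroxy-6-endo-[(3R)-3-hydroxy-6-methylhepta-1,5-dien-2-yl]-3-endo-methyl-7-oxabicyclo[2.2.1]heptan-2-one | O=C1[C@@H](C)[C@@H]2O[C@H]1[C@H](C(=C)[C@@H](CC=C(C)C)O)[C@@H]2O
F3 | step 17 | 6β-(tert-butyldimethylsilyloxy) analogue of 26 | CC(C)(C)[Si](C)(C)O[C@@H]1C(=O)C(C)=C[C@@H](O[Si](CC)(CC)CC)[C@H]1C(=C)[C@@H](C[C@@H]2OC2(C)C)O[Si](CC)(CC)CC
F4 | step 17 | 6β-(tert-butyldimethylsilyloxy) analogue of 27 | CC(C)(C)[Si](C)(C)O[C@@H]1C(=O)C(C)=C[C@@H](O)[C@H]1C(=C)[C@@H](C[C@@H]2OC2(C)C)O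
F5 | step 17 | 6β-(tert-butyldimethylsilyloxy) analogue of 28 | C=C([C@@H]1[C@H](O)[C@@H]2O[C@]2(C)C(=O)[C@H]1O[Si](C)(C)C(C)(C)C)[C@@H](C[C@@H]1OC1(C)C)O
F6 | step 17 | 2,9-bis-angelate with C6 tert-butyldimethylsilyl ether | C=C([C@@H]1[C@H](OC(=O)/C(C)=C\C)[C@@H]2O[C@]2(C)C(=O)[C@H]1O[Si](C)(C)C(C)(C)C)[C@@H](C[C@@H]1OC1(C)C)OC(=O)/C(C)=C\C
F7 | step 17 | 2,9-bis-angelate with free C6 hydroxyl (6-O-deacetyl target) | C=C([C@@H]1[C@H](OC(=O)/C(C)=C\C)[C@@H]2O[C@]2(C)C(=O)[C@H]1O)[C@@H](C[C@@H]1OC1(C)C)OC(=O)/C(C)=C\C
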